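**Retrosynthetic overview**

1. Target 13 ← hydrogenolysis of two benzyl ethers ← 3-O-hexanoylation ← DDQ oxidation of the C4 carbinol ← OsO4 cis-dihydroxylation of flav-3-ene 8, anti to the C2 phenyl group.
2. Feature used: in ring C (the pyranone ring) C3 carries the ester oxygen and its neighbour C4 is the ketone carbon, so the C3–C4 bond is traced back to the C3=C4 alkene of a 2H-chromene.
3. 8 ← ring-closing metathesis of diene 7 (aryl vinyl group plus the vinyl group of a 1-phenylallyl aryl ether), which forms C3=C4 and closes ring C.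
4. 7 ← iridium-catalysed asymmetric allylic etherification (sets C2 and the O1–C2 bond) of vinylphenol 3 with cinnamyl methyl carbonate 5; 3 ← Wittig methylenation ← selective dibenzylation of 2,4,6-trihydroxybenzaldehyde 1.
5. Ring order: rings A and B come with the starting materials; ring C is the only ring built (step 5).

Key step: step 5

Remark on configuration: the target is read as (2R,3R), 2,3-trans. C2 has the same spatial arrangement throughout; it is named S in 7 and 8 and R from 9 onwards only because the CIP rank of phenyl against the neighbouring carbon changes. Likewise C3 is S in 9 and R in 10, 12 and 13 without any spatial change.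

Assumption: the (Sa,S,S) enantiomer of the phosphoramidite ligand is taken to deliver the (S)-ether 7. If the first run shows the opposite sense, the (Ra,R,R) ligand is used and nothing else changes.

**Route**

Step 1
Reactants: 1 2,4,6-trihydroxybenzaldehyde
Product: 2 2,4-bis(benzyloxy)-6-hydroxybenzaldehyde
Conditions: BnBr (2.05 equiv), K2CO3 (2.2 equiv), DMF, 0 °C to rt
Reagents that add atoms: benzyl bromide, BrCc1ccccc1
Why: Williamson etherification; the para hydroxyl is the most acidic and reacts first, one ortho hydroxyl follows, and the last ortho hydroxyl, held in a hydrogen bond to the formyl group, is the least nucleophilic, so at this stoichiometry the dibenzyl ether with one free chelated phenol should be the main product.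

Step 2
Reactants: 2 2,4-bis(benzyloxy)-6-hydroxybenzaldehyde
Product: 3 3,5-bis(benzyloxy)-2-vinylphenol
Conditions: MePPh3Br (2.5 equiv), KOtBu (2.5 equiv), THF, 0 °C to 40 °C; neutral aqueous work-up, product used promptly
Reagents that add atoms: methyltriphenylphosphonium bromide, C[P+](c1ccccc1)(c1ccccc1)c1ccccc1.[Br-]
Why: Wittig methylenation; the unstabilised ylide is used in excess because the acidic phenol consumes base, and it is reactive enough to methylenate the electron-rich ortho-hydroxy aldehyde, as is standard for the conversion of salicylaldehydes into 2-vinylphenols.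

Step 3
Reactants: 4 (E)-cinnamyl alcohol
Product: 5 (E)-cinnamyl methyl carbonate
Conditions: ClCO2Me (1.3 equiv), pyridine (2 equiv), CH2Cl2, 0 °C
Reagents that add atoms: methyl chloroformate, COC(=O)Cl
Why: Alkoxycarbonylation of a primary allylic alcohol with a chloroformate under pyridine; it gives the standard leaving group for iridium-catalysed allylic substitution without touching the E alkene.

Step 4
Reactants: 3 3,5-bis(benzyloxy)-2-vinylphenol; 5 (E)-cinnamyl methyl carbonate
Product: 7 (S)-1,5-bis(benzyloxy)-3-[(1-phenylallyl)oxy]-2-vinylbenzene, via lithium 3,5-bis(benzyloxy)-2-vinylphenolate 6 (not isolated)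
Conditions: LiN(SiMe3)2 (1.0 equiv), THF, 0 °C; then 5 (1.2 equiv), [Ir(cod)Cl]2 (2 mol%), (Sa,S,S)-O,O'-(1,1'-binaphthyl-2,2'-diyl) N,N-bis(1-phenylethyl)phosphoramidite (4 mol%, catalyst pre-activated with n-PrNH2), THF, 50 °C; aqueous work-up
Reagents that add atoms: lithium bis(trimethylsilyl)amide, [Li+].C[Si](C)(C)[N-][Si](C)(C)C (its lithium is held only in intermediate 6, not in 7)
Why: Iridium-catalysed asymmetric allylic etherification; the cyclometalated iridium–phosphoramidite complex ionises 5 to a 1-phenylallyl complex, the lithium phenoxide attacks the phenyl-bearing terminus to give the branched ether, and the chiral ligand fixes the face of attack so that the new stereocentre (the later C2) should be S.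

Step 5
Reactants: 7 (S)-1,5-bis(benzyloxy)-3-[(1-phenylallyl)oxy]-2-vinylbenzene
Product: 8 (2S)-5,7-bis(benzyloxy)-2-phenyl-2H-chromene
Conditions: RuCl2(=CHPh)(H2IMes)(PCy3) (second-generation Grubbs catalyst, 5 mol%), 1,4-benzoquinone (10 mol%), degassed CH2Cl2 (0.01 M), 30 °C, exclusion of light
Reagents that add atoms: none
Why: Ring-closing olefin metathesis: the ruthenium benzylidene exchanges onto the terminal vinyl group of the 1-phenylallyl ether, the new alkylidene adds to the ortho styrenyl double bond to give a ruthenacyclobutane, and cycloreversion releases the chromene and Ru=CH2, the two terminal CH2 groups leaving as ethylene. The closest known reaction is the ring-closing metathesis of 2-vinylaryl allyl ethers to 2H-chromenes with the same catalyst. Ring C is closed as a six-membered ring by forming the C3=C4 double bond between two tethered monosubstituted alkenes, the O1–C2 and C4–C4a bonds being already in place. No stereocentre is created, and C2 keeps its configuration from step 4 because none of its bonds takes part. The step needs ring closure to outrun intermolecular metathesis, which the ortho placement of the two vinyl groups and high dilution secure; it also needs the allylic ether centre to stay untouched, for which benzoquinone intercepts ruthenium hydrides (no double-bond migration) and low temperature and darkness prevent 6π ring-opening of the chromene.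

Step 6
Reactants: 8 (2S)-5,7-bis(benzyloxy)-2-phenyl-2H-chromene
Product: 9 (2R,3S,4S)-5,7-bis(benzyloxy)-2-phenylchromane-3,4-diol
Conditions: OsO4 (3 mol%), N-methylmorpholine N-oxide (1.5 equiv), acetone/H2O 5:1, 0 °C to rt, dark
Reagents that add atoms: osmium tetroxide, O=[Os](=O)(=O)=O; N-methylmorpholine N-oxide, C[N+]1([O-])CCOCC1; water, O
Why: Upjohn syn-dihydroxylation; OsO4 adds to the C3=C4 face opposite the C2 phenyl group (substrate control from C2), which sets C3 and C4 together as a cis diol with the C3 hydroxyl trans to phenyl.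

Step 7
Reactants: 9 (2R,3S,4S)-5,7-bis(benzyloxy)-2-phenylchromane-3,4-diol
Product: 10 (2R,3R)-5,7-bis(benzyloxy)-3-hydroxy-2-phenylchroman-4-one
Conditions: DDQ (1.1 equiv), dry 1,4-dioxane, rt, dark
Reagents that add atoms: none
Why: DDQ oxidation of an electron-rich benzylic alcohol by hydride abstraction from C4–H, the cation being stabilised by O1 and by the 5- and 7-benzyloxy groups; the C3 carbinol is not benzylic and should stay, and C2 and C3 are not touched.

Step 8
Reactants: 10 (2R,3R)-5,7-bis(benzyloxy)-3-hydroxy-2-phenylchroman-4-one; 11 hexanoyl chloride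
Product: 12 (2R,3R)-5,7-bis(benzyloxy)-4-oxo-2-phenylchroman-3-yl hexanoate
Conditions: 11 (1.2 equiv), pyridine (2 equiv), DMAP (5 mol%), CH2Cl2, 0 °C
Reagents that add atoms: none
Why: DMAP-catalysed acylation of the only free hydroxyl through the N-acylpyridinium ion; the weak base and low temperature should avoid enolisation at C3 and retro-oxa-Michael opening of ring C, so the trans arrangement is kept.

Step 9
Reactants: 12 (2R,3R)-5,7-bis(benzyloxy)-4-oxo-2-phenylchroman-3-yl hexanoate
Product: 13 (2R,3R)-5,7-dihydroxy-4-oxo-2-phenylchroman-3-yl hexanoate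
Conditions: H2 (1 atm), Pd/C (10% palladium on carbon), EtOAc, rt, stopped after uptake of two equivalents
Reagents that add atoms: none
Why: Catalytic hydrogenolysis of two aryl benzyl ethers; the ester, the aryl ketone (hydrogen-bonded to the freed 5-hydroxyl) and the C2–O1 bond should survive under these mild neutral conditions when the reaction is stopped at two equivalents.

**Compound list**

1 | 2,4,6-trihydroxybenzaldehyde | O=Cc1c(O)cc(O)cc1O | starting material
2 | 2,4-bis(benzyloxy)-6-hydroxybenzaldehyde | O=Cc1c(O)cc(OCc2ccccc2)cc1OCc1ccccc1 | intermediate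
3 | 3,5-bis(benzyloxy)-2-vinylphenol | C=Cc1c(O)cc(OCc2ccccc2)cc1OCc1ccccc1 | intermediate
4 | (E)-cinnamyl alcohol | OC/C=C/c1ccccc1 | starting material
5 | (E)-cinnamyl methyl carbonate | COC(=O)OC/C=C/c1ccccc1 | intermediate
6 | lithium 3,5-bis(benzyloxy)-2-vinylphenolate | [Li+].[O-]c1cc(OCc2ccccc2)cc(OCc2ccccc2)c1C=C | intermediate (not isolated)
7 | (S)-1,5-bis(benzyloxy)-3-[(1-phenylallyl)oxy]-2-vinylbenzene | C=C[C@H](Oc1cc(OCc2ccccc2)cc(OCc2ccccc2)c1C=C)c1ccccc1 | intermediate
8 | (2S)-5,7-bis(benzyloxy)-2-phenyl-2H-chromene | C1=Cc2c(OCc3ccccc3)cc(OCc3ccccc3)cc2O[C@@H]1c1ccccc1 | intermediate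
9 | (2R,3S,4S)-5,7-bis(benzyloxy)-2-phenylchromane-3,4-diol | O[C@H]1[C@@H](O)c2c(OCc3ccccc3)cc(OCc3ccccc3)cc2O[C@@H]1c1ccccc1 | intermediate
10 | (2R,3R)-5,7-bis(benzyloxy)-3-hydroxy-2-phenylchroman-4-one | O[C@H]1C(=O)c2c(OCc3ccccc3)cc(OCc3ccccc3)cc2O[C@@H]1c1ccccc1 | intermediate
11 | hexanoyl chloride | CCCCCC(=O)Cl | starting material
12 | (2R,3R)-5,7-bis(benzyloxy)-4-oxo-2-phenylchroman-3-yl hexanoate | CCCCCC(=O)O[C@H]1C(=O)c2c(OCc3ccccc3)cc(OCc3ccccc3)cc2O[C@@H]1c1ccccc1 | intermediate
13 | (2R,3R)-5,7-dihydroxy-4-oxo-2-phenylchroman-3-yl hexanoate | CCCCCC(=O)O[C@H]1C(=O)c2c(O)cc(O)cc2O[C@@H]1c1ccccc1 | target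

**Step count and risks**

Total step count: 9. Longest linear sequence: 8 steps (steps 1, 2, 4, 5, 6, 7, 8, 9 from compound 1).

Steps most likely to fail:

Step 4. The very electron-rich phenoxide may be allylated on ring carbon instead of oxygen, attack may occur at the unsubstituted allyl terminus to give the linear ether, or the ortho-vinyl group may lower the enantioselectivity. The fallback sets out from 3 and comes back at 7. It is a Mitsunobu etherification of 3 with (R)-1-phenylprop-2-en-1-ol F1 (bought as the single enantiomer), PPh3 and diisopropyl azodicarboxylate in toluene at −20 to 0 °C. SN2 displacement at the carbinol carbon with inversion should give (S)-7, so the stereocentre comes from the alcohol and not from a catalyst.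

Step 5. Enantiopurity at C2 may be lost through ruthenium-hydride double-bond migration or through reversible 6π ring-opening of the donor-substituted chromene, and the catalyst may stall on the 2,6-dioxygenated styrene. The fallback avoids any 2H-chromene; it sets out from 2 and comes back at 10.
- Protection of 2 with MOMCl and iPr2NEt in CH2Cl2 should give 2,4-bis(benzyloxy)-6-(methoxymethoxy)benzaldehyde F2.
- Addition of (E)-PhCH=CHMgBr in THF at −78 °C should give (E)-1-[2,4-bis(benzyloxy)-6-(methoxymethoxy)phenyl]-3-phenylprop-2-en-1-ol F3.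
- Oxidation with MnO2 in CH2Cl2 should give the chalcone (E)-1-[2,4-bis(benzyloxy)-6-(methoxymethoxy)phenyl]-3-phenylprop-2-en-1-one F4.
- Juliá–Colonna epoxidation (poly-L-leucine, urea–H2O2, DBU, THF) should give [2,4-bis(benzyloxy)-6-(methoxymethoxy)phenyl][(2R,3S)-3-phenyloxiran-2-yl]methanone F5.
- HCl in MeOH/THF at 45 °C should remove the MOM group and let the freed phenol open the epoxide at the benzylic carbon with inversion. This closes ring C through the O1–C2 bond and should give trans-10, with C3 fixed by the epoxide.

Step 7. The oxidant may fail to distinguish the C4 and C3 carbinols, may cleave the cis-glycol, or may dehydrogenate further towards the flavonol; the by-product hydroquinone may also ionise the C4 hydroxyl. The fallback sets out from 8 and comes back at 12, with C3 acylated before C4 is oxidised so that no chemoselectivity between two carbinols is needed.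
- Hydroboration–oxidation of 8 (BH3·THF, THF, 0 °C; then NaOH/H2O2), with boron adding to C3 anti to the phenyl group, should give (2R,3S)-5,7-bis(benzyloxy)-2-phenylchroman-3-ol F6.
- Acylation with 11, pyridine and DMAP in CH2Cl2 should give (2R,3S)-5,7-bis(benzyloxy)-2-phenylchroman-3-yl hexanoate F7.
- Benzylic C4–H oxidation with DDQ in CH2Cl2/H2O should give (2R,3S)-5,7-bis(benzyloxy)-4-hydroxy-2-phenylchroman-3-yl hexanoate F8 as a mixture of C4 epimers.
- Dess–Martin periodinane in CH2Cl2 should convert both epimers into 12.

**Further compounds**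

F1 | step 4 | (R)-1-phenylprop-2-en-1-ol | C=C[C@@H](O)c1ccccc1
F2 | step 5 | 2,4-bis(benzyloxy)-6-(methoxymethoxy)benzaldehyde | O=Cc1c(OCOC)cc(OCc2ccccc2)cc1OCc1ccccc1
F3 | step 5 | (E)-1-[2,4-bis(benzyloxy)-6-(methoxymethoxy)phenyl]-3-phenylprop-2-en-1-ol (racemic at the carbinol) | OC(/C=C/c1ccccc1)c1c(OCOC)cc(OCc2ccccc2)cc1OCc1ccccc1
F4 | step 5 | (E)-1-[2,4-bis(benzyloxy)-6-(methoxymethoxy)phenyl]-3-phenylprop-2-en-1-one | O=C(/C=C/c1ccccc1)c1c(OCOC)cc(OCc2ccccc2)cc1OCc1ccccc1
F5 | step 5 | [2,4-bis(benzyloxy)-6-(methoxymethoxy)phenyl][(2R,3S)-3-phenyloxiran-2-yl]methanone | O=C(c1c(OCOC)cc(OCc2ccccc2)cc1OCc1ccccc1)[C@@H]1O[C@H]1c1ccccc1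
F6 | step 7 | (2R,3S)-5,7-bis(benzyloxy)-2-phenylchroman-3-ol | O[C@H]1Cc2c(OCc3ccccc3)cc(OCc3ccccc3)cc2O[C@@H]1c1ccccc1
F7 | step 7 | (2R,3S)-5,7-bis(benzyloxy)-2-phenylchroman-3-yl hexanoate | CCCCCC(=O)O[C@H]1Cc2c(OCc3ccccc3)cc(OCc3ccccc3)cc2O[C@@H]1c1ccccc1
F8 | step 7 | (2R,3S)-5,7-bis(benzyloxy)-4-hydroxy-2-phenylchroman-3-yl hexanoate (both C4 epimers) | CCCCCC(=O)O[C@H]1C(O)c2c(OCc3ccccc3)cc(OCc3ccccc3)cc2O[C@@H]1c1ccccc1
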